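**Assumption:** the target has no stereocentre and is achiral. "Single enantiomer" is therefore read as the single (E)-alkene isomer, which is the only stereochemical element to control.

## Retrosynthetic overview
(Chain numbered C1 at the methoxyphenol ring A to C14 at the resorcinol ring B.)
1. The E-C8=C9 alkene and the three free OH groups come from an internal alkyne tris(benzyl ether). One Na/NH3 step does the anti-reduction and the O-debenzylation together.
2. C13–C14: an alkyl Grignard reagent couples with commercial 3,5-bis(benzyloxy)benzyl bromide under Cu catalysis.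
3. C7–C8: the lithium acetylide of 6-chloro-1-hexyne displaces bromide from ArA(CH2)7Br (Br reacts in preference to Cl).
4. ArA–C1: an aryl Grignard reagent couples with excess 1,7-dibromoheptane under Cu catalysis.
5. No ring is formed. Both arenes are purchased, and the OMe/OH differentiation of ring A is bought in with 3-bromo-5-methoxyphenol.

## Route

**Step 1**
Reactants: 1 (3-bromo-5-methoxyphenol); 2 (benzyl bromide)
Product: 3, 1-(benzyloxy)-3-bromo-5-methoxybenzene
Conditions: BnBr (1.1 equiv), K2CO3 (2 equiv), DMF, rt, 12 h
Reagents that add atoms: benzyl bromide, BrCc1ccccc1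
Why: Williamson ether synthesis masks the acidic phenol for the organometallic steps, using a group that the final dissolving-metal step removes at no extra cost.

**Step 2**
Reactants: 3; 4 (1,7-dibromoheptane)
Product: 5, 1-(benzyloxy)-3-(7-bromoheptyl)-5-methoxybenzene
Conditions: (i) Mg, cat. I2, THF, reflux, 2 h; (ii) add to 4 (3 equiv), Li2CuCl4 (5 mol %), THF, 0 °C to rt; recover excess 4
Reagents that add atoms: 1,7-dibromoheptane, BrCCCCCCCBr
Why: Kochi-type Cu-catalysed coupling of an aryl Grignard reagent with a primary alkyl bromide, where the excess dibromide enforces mono-substitution and the aryl ethers are inert.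

**Step 3**
Reactants: 5; 6 (6-chloro-1-hexyne)
Product: 7, 1-(benzyloxy)-3-(13-chlorotridec-8-yn-1-yl)-5-methoxybenzene
Conditions: 6 (1.5 equiv), n-BuLi (1.45 equiv), THF, −78 to 0 °C; then DMPU and 5 (1.0 equiv), 0 °C to rt, 16 h; no iodide additive
Reagents that add atoms: 6-chloro-1-hexyne, C#CCCCCCl
Why: SN2 alkylation of a lithium acetylide, in which the primary bromide reacts far faster than the primary chloride in THF/DMPU at or below rt, so the chloride survives as the next handle.

**Step 4**
Reactants: 7; 8 (3,5-bis(benzyloxy)benzyl bromide)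
Product: 9, 1-(benzyloxy)-3-{14-[3,5-bis(benzyloxy)phenyl]tetradec-8-yn-1-yl}-5-methoxybenzene
Conditions: (i) Mg (3 equiv, activated with BrCH2CH2Br), THF, reflux, 3 h; (ii) 8 (0.9 equiv), Li2CuCl4 (5 mol %), THF, −20 °C to rt
Reagents that add atoms: 3,5-bis(benzyloxy)benzyl bromide, BrCc1cc(OCc2ccccc2)cc(OCc2ccccc2)c1
Why: Kochi Cu-catalysed coupling of a primary alkyl Grignard reagent with a reactive benzylic bromide; the unactivated internal alkyne and the aryl ethers do not react with RMgCl or catalytic Cu under these conditions.

**Step 5**
Reactants: 9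
Product: 10, 5-[(6E)-14-(3-hydroxy-5-methoxyphenyl)tetradec-6-en-1-yl]benzene-1,3-diol
Conditions: Na (about 20 equiv), NH3(l)/THF 3:1, no alcohol, −78 to −33 °C, 2–3 h, Ar; isoprene, then solid NH4Cl; evaporate NH3; aq. HCl to pH 4; EtOAc extraction
Reagents that add atoms: none (only H is added)
Why: dissolving-metal (Birch-type) reduction gives the E-alkene through the more stable trans-vinyl radical/anion. The same electrons cleave the three ArO–CH2Ph bonds. The resulting phenoxides, together with the absence of an alcohol proton source, protect both rings and the OMe group from Birch reduction.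

## Compound list
| No. | Name | SMILES | Role |
|---|---|---|---|
| 1 | 3-bromo-5-methoxyphenol | COc1cc(O)cc(Br)c1 | starting material |
| 2 | benzyl bromide | BrCc1ccccc1 | starting material |
| 3 | 1-(benzyloxy)-3-bromo-5-methoxybenzene | COc1cc(OCc2ccccc2)cc(Br)c1 | intermediate |
| 4 | 1,7-dibromoheptane | BrCCCCCCCBr | starting material |
| 5 | 1-(benzyloxy)-3-(7-bromoheptyl)-5-methoxybenzene | COc1cc(OCc2ccccc2)cc(CCCCCCCBr)c1 | intermediate |
| 6 | 6-chloro-1-hexyne | C#CCCCCCl | starting material |
| 7 | 1-(benzyloxy)-3-(13-chlorotridec-8-yn-1-yl)-5-methoxybenzene | COc1cc(OCc2ccccc2)cc(CCCCCCCC#CCCCCCl)c1 | intermediate |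
| 8 | 3,5-bis(benzyloxy)benzyl bromide | BrCc1cc(OCc2ccccc2)cc(OCc2ccccc2)c1 | starting material |
| 9 | 1-(benzyloxy)-3-{14-[3,5-bis(benzyloxy)phenyl]tetradec-8-yn-1-yl}-5-methoxybenzene | COc1cc(OCc2ccccc2)cc(CCCCCCCC#CCCCCCc2cc(OCc3ccccc3)cc(OCc3ccccc3)c2)c1 | intermediate |
| 10 | 5-[(6E)-14-(3-hydroxy-5-methoxyphenyl)tetradec-6-en-1-yl]benzene-1,3-diol | COc1cc(O)cc(CCCCCCC/C=C/CCCCCc2cc(O)cc(O)c2)c1 | target |

## Summary
**Total steps:** 5
**Longest linear sequence:** 5

**Three steps most likely to fail, with fallbacks**
1. **Step 5.** Risks are poor solubility or incomplete reduction, partial ring reduction, and erosion of E purity.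
   - Fallback: separate the two events. First carry out Ru-catalysed trans-hydrosilylation of 9 ([Cp*Ru(MeCN)3]PF6, (EtO)3SiH), then protodesilylation (AgF or CuI/TBAF) to give the E-alkene.
   - Then debenzylate with BCl3/pentamethylbenzene at −78 °C, which spares the alkene and the OMe group.
2. **Step 4.** Risks are sluggish Grignard formation from an advanced alkyl chloride and Wurtz homocoupling of 8.
   - Fallback: replace the sp3–sp3 coupling with a B-alkyl Suzuki–Miyaura coupling. Alkylate the acetylide of hept-1-en-6-yne with 5.
   - Hydroborate only the terminal alkene with 9-BBN, then couple with 1,3-bis(benzyloxy)-5-bromobenzene (Pd(dppf)Cl2, K3PO4) to reach the same compound 9.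
3. **Step 2.** Risks are double coupling, biaryl formation, or low conversion of the aryl Grignard reagent with the alkyl bromide.
   - Fallback: hydroborate hept-6-en-1-ol with 9-BBN and carry out a B-alkyl Suzuki coupling with aryl bromide 3.
   - Convert the resulting alcohol to bromide 5 by an Appel reaction (CBr4/PPh3). This avoids the aryl Grignard reagent entirely.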